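The unit I start from is the reciprocal minute: in it the feed brings electrophile into the winter flask at 0.0400 min⁻¹ of the charge.

all flasks: electrophile 10 mM (fed, over 25 min)

|  | nucleophile | buffer base | buffer acid | remark | time |
|---|---|---|---|---|---|
| winter | 18 mM | 30 mM | 1 mM | the very flask that is asked about, followed so far |  |
| summer | 18 mM | 30 mM | 1.5 mM | run made earlier |  |
| flask | 18.0 mM | 30.0 mM | 1.00 mM |  | 50 min |

* part of the electrophile that has reacted at 50 min
* pH of the solution at 50 min

Nucleophile stands in excess over the electrophile charge, so what I need is a second rate in the same unit, and the readings can give it.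

| run | time / min | electrophile / % | product / % |
|---|---|---|---|
| winter | 1.00 | 2.8 | 0.2 |
| winter | 3.00 | 11.7 | 1.5 |
| winter | 5.00 | 19.3 | 0 |
| winter | 8.00 | 29.5 | 2.8 |
| winter | 12.0 | 41.7 | 6.2 |
| winter | 15.0 | 51.4 | 10.6 |
| summer | 3.00 | 11.0 | 2.6 |
| summer | 6.00 | 21.9 | 0 |
| summer | 10.0 | 34.6 | 4.7 |
| summer | 12.0 | 43.6 | 6.6 |
| summer | 15.0 | 52.4 | 11.7 |
| summer | 20.0 | 63.7 | 15.5 |

(standard deviation of a reading: 1 percentage point)

In both runs [electrophile] climbs nearly in a line, so its time-integral is about the last reading times half the time. Product divided by that integral gives a pseudo-first-order constant: 0.0243 min⁻¹ from the last summer reading and 0.0275 min⁻¹ from the last winter one, each with the scatter of a reading. I take the later reading, from the summer run, for the winter flask as well, although the two runs differ in buffer acid.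

Dividing this rate by the feed's rate, so that time drops out, gives 0.608, the capture number (a Damköhler number). It is below one, so I expect electrophile to gather during the feed of the winter flask. With [nucleophile] held at its charge, I reckon that 74.9% of the charge stands at the end of the feed. From there, with both reagents falling one for one, I reckon 53.2% reacted at 50 min.

The forecast says 52% and pH 7.6. It stands below my figure, having been shaded down since “any later pH slowdown would lower conversion”.

The winter flask gives 48.9% and pH 6.85, both within the margins of the forecast.

    electrophile + nucleophile → acid + product + leaving group (k = 0.0240 M⁻¹ s⁻¹)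
    buffer acid ⇌ buffer base + acid, settled at all times (K = 1.60 × 10⁻⁶ M)
    protonated nucleophile ⇌ nucleophile + acid, settled at all times (K = 4.00 × 10⁻⁷ M)

In the winter flask at 26.0 min the half-life of electrophile by the step with nucleophile is 36 min, longer than the feed of 25 min, so the capture number reckoned for that moment from that half-life is 0.481, and at 50.0 min the winter flask still holds 51.1% of the charged electrophile. In a neighbour flask with 72 mM of nucleophile, its other charges as in the recipe, my capture number from the readings scales to 2.43, above one, and that neighbour has 5.34% of the charged electrophile left at 50.0 min.

(The earlier runs and the new flask were computed with made-up constants; the scatter is artificial.)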